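**Retrosynthetic overview**
1. Last disconnection: the coumarin C4–O bond of the 1,3-dioxine. The target comes from silyl-protected hydroxy 1,2-diketone 19, which carries a 4-phenoxycoumarin; fluoride gives alkoxide, then six-ring hemiketal, then addition–elimination at C4.
2. Enabling feature: coumarin C4 is the β-carbon of the vinylogous carbonate O1–C2(=O)–C3=C4–OAr, and the inner diketone carbonyl lies δ to the carbinol oxygen on the C3 substituent. Hemiketalisation therefore builds the tetrahydropyran and leaves its anomeric O⁻ 1,3 to C3, one bond from C4.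
3. 19 comes from cyclopentenyl triflate 16 and dithiane-masked ethyl ketone 10 (Pd α-alkenylation, then Hg(II) unmasking).
4. 16 comes from a three-component union of cyclopent-2-enone, Me2Zn and coumarin aldehyde 4 (conjugate addition/anti-aldol sets three stereocentres), then silylation and kinetic enol triflation.
5. Ring order: coumarin (steps 1–3), cyclopentene (from cyclopentenone, steps 6–8), then tetrahydropyran and 1,3-dioxine together in the last step.

Key step: step 11

Assumption: compounds 1, 5, 6, 8 and 11 and all named reagents are commercial; the copper ligand antipode is the one that delivers the (S)-methyl centre.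

**Step 1**
Reactants: 1 1-(2-hydroxy-6-methylphenyl)ethan-1-one
Product: 2 4-hydroxy-5-methyl-2H-chromen-2-one
Conditions: NaH (3 equiv), (EtO)2CO, toluene, 110 °C; then aq. HCl
Reagents that add atoms: diethyl carbonate, CCOC(=O)OCC
Why: Claisen-type C-acylation of the methyl ketone enolate by the carbonate, then lactonisation by the phenoxide, is the standard 4-hydroxycoumarin synthesis.

**Step 2**
Reactants: 2 4-hydroxy-5-methyl-2H-chromen-2-one
Product: 3 4-chloro-5-methyl-2-oxo-2H-chromene-3-carbaldehyde
Conditions: POCl3, DMF, 0 → 60 °C; then ice–water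
Reagents that add atoms: N,N-dimethylformamide, CN(C)C=O; phosphoryl chloride, O=P(Cl)(Cl)Cl; water, O
Why: Vilsmeier–Haack reaction; the chloroiminium ion formylates nucleophilic C3 and turns the vinylogous acid OH at C4 into chloride.

**Step 3**
Reactants: 3 4-chloro-5-methyl-2-oxo-2H-chromene-3-carbaldehyde
Product: 4 5-methyl-2-oxo-4-phenoxy-2H-chromene-3-carbaldehyde
Conditions: PhOH, K2CO3, MeCN, 23 °C
Reagents that add atoms: phenol, Oc1ccccc1
Why: Addition–elimination (SNV) at C4, activated by both the lactone and the formyl group; phenoxy is a leaving group that is inert to Pd(0) and hindered amide bases yet still displaceable by an alkoxide later.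

**Step 4**
Reactants: 5 3-methylbutanal; 6 propane-1,3-dithiol
Product: 7 2-(2-methylpropyl)-1,3-dithiane
Conditions: BF3·OEt2 (cat.), CH2Cl2, 0 → 23 °C
Reagents that add atoms: none
Why: Lewis-acid-catalysed dithioacetalisation of an unhindered aldehyde.

**Step 5**
Reactants: 7 2-(2-methylpropyl)-1,3-dithiane; 8 N-methoxy-N-methylpropanamide
Product: 10 1-[2-(2-methylpropyl)-1,3-dithian-2-yl]propan-1-one, via 2-lithio-2-(2-methylpropyl)-1,3-dithiane 9 (not isolated)
Conditions: n-BuLi, THF, −30 °C; then 8, −78 → 0 °C; aq. NH4Cl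
Reagents that add atoms: none
Why: Corey–Seebach umpolung; the lithiodithiane is acylated by the Weinreb amide, whose chelated tetrahedral adduct prevents over-addition.

**Step 6**
Reactants: 11 cyclopent-2-en-1-one; 4 5-methyl-2-oxo-4-phenoxy-2H-chromene-3-carbaldehyde
Product: 13 3-{(R)-hydroxy[(1S,2S)-2-methyl-5-oxocyclopentyl]methyl}-5-methyl-4-phenoxy-2H-chromen-2-one, via methylzinc (S)-3-methylcyclopent-1-en-1-olate 12 (not isolated)
Conditions: Me2Zn, Cu(OTf)2 (2 mol%), chiral amino-acid-based Schiff-base phosphine ligand (5 mol%), toluene, −30 °C; then 4, −30 °C; aq. NH4Cl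
Reagents that add atoms: dimethylzinc, C[Zn]C
Why: Cu-catalysed asymmetric conjugate addition/aldol three-component coupling; the ligand sets the methyl-bearing centre, the aldehyde enters anti to that methyl (2,3-trans), and the ring-locked E-enolate reacts through a Zimmerman–Traxler chair to give the anti carbinol.

**Step 7**
Reactants: 13 the aldol from step 6
Product: 14 5-methyl-3-{(R)-[(1S,2S)-2-methyl-5-oxocyclopentyl][(triethylsilyl)oxy]methyl}-4-phenoxy-2H-chromen-2-one
Conditions: TESOTf, 2,6-lutidine, CH2Cl2, −78 °C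
Reagents that add atoms: triethylsilyl trifluoromethanesulfonate, CC[Si](CC)(CC)OS(=O)(=O)C(F)(F)F
Why: Silylation of the secondary alcohol blocks retro-aldol and β-elimination in the enolate steps that follow.

**Step 8**
Reactants: 14 the silyl ether from step 7
Product: 16 (4S,5S)-4-methyl-5-{(R)-(5-methyl-2-oxo-4-phenoxy-2H-chromen-3-yl)[(triethylsilyl)oxy]methyl}cyclopent-1-en-1-yl trifluoromethanesulfonate, via kinetic lithium enolate 15 (not isolated)
Conditions: LDA, THF, −78 °C; then Comins' reagent, −78 → −40 °C; aq. NH4Cl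
Reagents that add atoms: N-(5-chloropyridin-2-yl)bis(trifluoromethanesulfonimide), Clc1ccc(nc1)N(S(=O)(=O)C(F)(F)F)S(=O)(=O)C(F)(F)F
Why: Kinetic deprotonation at the unsubstituted α'-CH2 (away from the branched α-carbon) and O-triflation put the C=C where the cyclopentene double bond of the target lies.

**Step 9**
Reactants: 16 the enol triflate from step 8; 10 1-[2-(2-methylpropyl)-1,3-dithian-2-yl]propan-1-one
Product: 18 5-methyl-3-{(R)-[(1R,5S)-5-methyl-2-{1-[2-(2-methylpropyl)-1,3-dithian-2-yl]-1-oxopropan-2-yl}cyclopent-2-en-1-yl][(triethylsilyl)oxy]methyl}-4-phenoxy-2H-chromen-2-one (both epimers at the propan-2-yl carbon), via chlorozinc enolate 17 (not isolated)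
Conditions: 10, LiHMDS, THF, −78 °C; ZnCl2, → 0 °C; then 16, Pd(dba)2 (5 mol%), Q-Phos (5 mol%), 23 °C; aq. NH4Cl at −78 °C
Reagents that add atoms: none
Why: Pd-catalysed α-alkenylation of a ketone enolate (Negishi-type coupling of the zinc enolate with the alkenyl triflate); only the ethyl side of 10 can enolise, the new CH(CH3) centre forms unselectively and is corrected in step 11, and cold α-protonation of the product enolate keeps the alkene out of conjugation.

**Step 10**
Reactants: 18 the dithiane ketone from step 9
Product: 19 5-methyl-3-{(R)-[(1R,5S)-5-methyl-2-(6-methyl-3,4-dioxoheptan-2-yl)cyclopent-2-en-1-yl][(triethylsilyl)oxy]methyl}-4-phenoxy-2H-chromen-2-one (both epimers at heptane C2)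
Conditions: Hg(ClO4)2·3H2O, CaCO3, THF/H2O (5:1), 0 °C
Reagents that add atoms: water, O
Why: Hg(II)-assisted hydrolysis of a 2-acyl-1,3-dithiane to the 1,2-diketone (Corey–Seebach unmasking); the carbonate buffer should spare the silyl ether and the β,γ-alkene.

**Step 11**
Reactants: 19 the silyl-protected diketone from step 10
Product: 22 CNP0310889.1, via desilylated hydroxy diketone 20 (not isolated), via cyclic hemiketal 21 (not isolated)
Conditions: TBAF (1.2 equiv), THF, 0 → 23 °C; aq. NH4Cl
Reagents that add atoms: none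
Why: Fluoride cleaves the Si–O bond; the carbinol alkoxide of 20 adds to the inner diketone carbonyl (6-exo-trig) to give the tetrahydropyran hemiketal alkoxide of 21, whose oxygen adds to coumarin C4 (6-endo-trig oxa-conjugate addition to the vinylogous carbonate), and the lactone enolate expels phenoxide (addition–elimination), closing the 1,3-dioxine. The closest known reaction types are the alkoxide → hemiacetal alkoxide → oxa-conjugate addition relay used for syn-1,3-diol acetals, and the exchange of 4-chloro or 4-aryloxy groups of coumarins by alkoxides. The ketal carbon has no freedom: only the hemiketal anomer whose O⁻ is cis to the coumarinyl group across the ring oxygen can reach C4, and the anomers interconvert through the open diketone. The CH(CH3) centre next to it is α to the diketone and allylic, so it epimerises through the dienolate in the basic fluoride medium; in the boat-like closing transition state its methyl eclipses either the small attacking oxygen (target epimer) or the isovaleryl group while also meeting the cyclopentene vinyl hydrogen (wrong epimer), so the target epimer should be drained (dynamic kinetic resolution). The carbinol centre from step 6 cannot invert, since its alkoxide has no retro-aldol partner and cannot reach C4 itself (four-membered ring). The step needs O-attack at C4 to outrun γ-protonation of the dienolate; phenoxide, a leaving group less basic than the hemiketal alkoxide, and the irreversible loss of phenol are meant to secure this.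

**Compound list**
1 | 1-(2-hydroxy-6-methylphenyl)ethan-1-one | CC(=O)c1c(C)cccc1O | starting material
2 | 4-hydroxy-5-methyl-2H-chromen-2-one | Cc1cccc2oc(=O)cc(O)c12 | intermediate
3 | 4-chloro-5-methyl-2-oxo-2H-chromene-3-carbaldehyde | Cc1cccc2oc(=O)c(C=O)c(Cl)c12 | intermediate
4 | 5-methyl-2-oxo-4-phenoxy-2H-chromene-3-carbaldehyde | Cc1cccc2oc(=O)c(C=O)c(Oc3ccccc3)c12 | intermediate
5 | 3-methylbutanal | CC(C)CC=O | starting material
6 | propane-1,3-dithiol | SCCCS | starting material
7 | 2-(2-methylpropyl)-1,3-dithiane | CC(C)CC1SCCCS1 | intermediate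
8 | N-methoxy-N-methylpropanamide | CCC(=O)N(C)OC | starting material
9 | 2-lithio-2-(2-methylpropyl)-1,3-dithiane | [Li]C1(CC(C)C)SCCCS1 | intermediate
10 | 1-[2-(2-methylpropyl)-1,3-dithian-2-yl]propan-1-one | CCC(=O)C1(CC(C)C)SCCCS1 | intermediate
11 | cyclopent-2-en-1-one | O=C1C=CCC1 | starting material
12 | methylzinc (S)-3-methylcyclopent-1-en-1-olate | C[Zn]OC1=C[C@@H](C)CC1 | intermediate
13 | 3-{(R)-hydroxy[(1S,2S)-2-methyl-5-oxocyclopentyl]methyl}-5-methyl-4-phenoxy-2H-chromen-2-one | Cc1cccc2oc(=O)c([C@H](O)[C@H]3C(=O)CC[C@@H]3C)c(Oc4ccccc4)c12 | intermediate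
14 | triethylsilyl ether of 13 | Cc1cccc2oc(=O)c([C@H](O[Si](CC)(CC)CC)[C@H]3C(=O)CC[C@@H]3C)c(Oc4ccccc4)c12 | intermediate
15 | lithium enolate of 14, enolised toward the ring CH2 | Cc1cccc2oc(=O)c([C@H](O[Si](CC)(CC)CC)[C@H]3C(O[Li])=CC[C@@H]3C)c(Oc4ccccc4)c12 | intermediate
16 | (4S,5S)-4-methyl-5-{(R)-(5-methyl-2-oxo-4-phenoxy-2H-chromen-3-yl)[(triethylsilyl)oxy]methyl}cyclopent-1-en-1-yl trifluoromethanesulfonate | Cc1cccc2oc(=O)c([C@H](O[Si](CC)(CC)CC)[C@H]3C(OS(=O)(=O)C(F)(F)F)=CC[C@@H]3C)c(Oc4ccccc4)c12 | intermediate
17 | chlorozinc enolate of 10 | CC=C(O[Zn]Cl)C1(CC(C)C)SCCCS1 | intermediate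
18 | dithiane-masked coupling product, (R)-carbinol, (1R,5S)-cyclopentene, epimers at the side-chain CH(CH3) | Cc1cccc2oc(=O)c([C@H](O[Si](CC)(CC)CC)[C@H]3C(=CC[C@@H]3C)C(C)C(=O)C4(CC(C)C)SCCCS4)c(Oc5ccccc5)c12 | intermediate
19 | silyl-protected 1,2-diketone, epimers at the side-chain CH(CH3) | Cc1cccc2oc(=O)c([C@H](O[Si](CC)(CC)CC)[C@H]3C(=CC[C@@H]3C)C(C)C(=O)C(=O)CC(C)C)c(Oc4ccccc4)c12 | intermediate
20 | desilylated hydroxy diketone (formed as its tetrabutylammonium alkoxide) | Cc1cccc2oc(=O)c([C@H](O)[C@H]3C(=CC[C@@H]3C)C(C)C(=O)C(=O)CC(C)C)c(Oc4ccccc4)c12 | intermediate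
21 | cyclic hemiketal: (1R,3R,4R,7S,7aR)-3-hydroxy-4,7-dimethyl-3-(3-methylbutanoyl)-1-(5-methyl-2-oxo-4-phenoxy-2H-chromen-3-yl)-1,3,4,6,7,7a-hexahydrocyclopenta[c]pyran, OH cis to the coumarinyl group | Cc1cccc2oc(=O)c([C@@H]3O[C@@](O)(C(=O)CC(C)C)[C@H](C)C4=CC[C@H](C)[C@@H]34)c(Oc5ccccc5)c12 | intermediate
22 | CNP0310889.1: 5-methylcoumarin fused at C3/C4 to the bridged ketal; ketal carbon S, coumarin-bearing CH–O R, ring-fusion CH R, cyclopentene CH(CH3) S, pyran CH(CH3) R | Cc1cccc2oc(=O)c3c(c12)O[C@@]1(C(=O)CC(C)C)O[C@@H]3[C@H]2C(=CC[C@@H]2C)[C@H]1C | target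

**Total step count:** 11. **Longest linear sequence:** 9 (steps 1, 2, 3, 6, 7, 8, 9, 10, 11).

**Steps most likely to fail**

Step 11. The coumarin bridge is trans to the cyclopentene bond at the ring-fusion carbon, so the tetrahydropyran must close through a boat and the closure may be slow. The free diketone could then suffer γ-protonation of its dienolate (alkene migrating into conjugation), α-ketol rearrangement, or incomplete equilibration at the CH(CH3) centre. The fallback closes the ring before the diketone is unmasked. It sets out from 18: TBAF in THF runs the same desilylation/hemiketalisation/addition–elimination on the mono-ketone, where no diketone enolate exists and the bulkier dithianyl group adds to the bias at the methyl centre. This gives the dithiane-masked bridged ketal F1, which Hg(ClO4)2/CaCO3 in wet THF converts to 22.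

Step 9. The coupling builds a tertiary carbon between a 2-substituted cyclopentenyl-Pd and an enolate flanked by a quaternary dithiane carbon, so transmetalation or reductive elimination may stall, or the enolate may attack the vinylogous ester. The fallback builds the side chain stepwise and sets out from 16:
- Suzuki coupling with isopropenylboronic acid pinacol ester (Pd(PPh3)4, K3PO4) gives the diene F2.
- 9-BBN adds to the 1,1-disubstituted alkene to give the B-alkyl-9-BBN adduct F3, which NaBO3 oxidises to the primary alcohol F4.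
- Dess–Martin oxidation gives the aldehyde F5.
- Lithiodithiane 9 at −78 °C gives the carbinol F6.
- Parikh–Doering oxidation returns to 18.

Step 6. Facial or anti/syn discrimination in the zinc aldol may be poor, or the zinc/copper mixture may attack C4 of aldehyde 4. The fallback separates the two events and sets out from 11. Cu-catalysed conjugate addition of MeMgBr (CuBr·SMe2, ferrocenyl diphosphine) with Me3SiCl trapping gives the silyl enol ether F7. MeLi then releases the copper-free lithium enolate F8, which adds to 4 at −78 °C with short contact time (kinetic anti aldol of the ring-locked E-enolate) and comes back at 13.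

**Further compounds**
F1 | step 11 | dithiane-masked bridged ketal (target with the isovaleryl C=O as 1,3-dithiane) | Cc1cccc2oc(=O)c3c(c12)O[C@@]1(C4(CC(C)C)SCCCS4)O[C@@H]3[C@H]2C(=CC[C@@H]2C)[C@H]1C
F2 | step 9 | isopropenyl diene from 16 | Cc1cccc2oc(=O)c([C@H](O[Si](CC)(CC)CC)[C@H]3C(=CC[C@@H]3C)C(C)=C)c(Oc4ccccc4)c12
F3 | step 9 | B-alkyl-9-BBN adduct of F2 | Cc1cccc2oc(=O)c([C@H](O[Si](CC)(CC)CC)[C@H]3C(=CC[C@@H]3C)C(C)CB4C5CCCC4CCC5)c(Oc6ccccc6)c12
F4 | step 9 | primary alcohol from F3 | Cc1cccc2oc(=O)c([C@H](O[Si](CC)(CC)CC)[C@H]3C(=CC[C@@H]3C)C(C)CO)c(Oc4ccccc4)c12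
F5 | step 9 | aldehyde from F4 | Cc1cccc2oc(=O)c([C@H](O[Si](CC)(CC)CC)[C@H]3C(=CC[C@@H]3C)C(C)C=O)c(Oc4ccccc4)c12
F6 | step 9 | α-hydroxy dithiane from F5 and 9 | Cc1cccc2oc(=O)c([C@H](O[Si](CC)(CC)CC)[C@H]3C(=CC[C@@H]3C)C(C)C(O)C4(CC(C)C)SCCCS4)c(Oc5ccccc5)c12
F7 | step 6 | (S)-trimethyl[(3-methylcyclopent-1-en-1-yl)oxy]silane | C[Si](C)(C)OC1=C[C@@H](C)CC1
F8 | step 6 | lithium (S)-3-methylcyclopent-1-en-1-olate | [Li]OC1=C[C@@H](C)CC1
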